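**Retrosynthetic overview**

1. The last bond is C11=C12, made by Wittig olefination of a C15 dienal (3,6‑dihydroxy‑4‑ene ring) with a C25 polyenynyl phosphonium salt; the C25 unit comes from an acetylenic C15 phosphonium salt and the C10 trienedial (C11'=C12'). Both halves use the same C6 enynol, once in a Sonogashira coupling (C6'–C7') and once as an acetylide added to a ring ketone (C6–C7, union at the fully substituted carbinol carbon).
2. The acetylenic ring (C1'–C6') is not cyclised but grown from a cyclopentane. A (chloromethylidene)cyclopentane is lithiated, the carbenoid rearranges by 1,2‑shift to a 3,3‑dimethylcyclohexyne, MeLi adds at C5' and iodine caps C6', all in one pot.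
3. Enabling feature: the tetrasubstituted C5'=C6' bond of that ring lies between the quaternary C1' (gem‑dimethyl) and the C4' methylene. It maps onto a cyclohexyne with two sterically different sp carbons; either alpha carbon of the cyclopentylidene migrates to the same alkyne, and the C3' carbinol carbon is beta to the migration and keeps its configuration.
4. The hydroxy‑ene ring (C1–C6) is taken intact from ketoisophorone: the C3 carbinol by asymmetric transfer hydrogenation, C6 by substrate‑controlled acetylide addition, the cis‑1,4 relationship by Mitsunobu inversion, the 7E alkene by hydroxyl‑directed alkyne reduction.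
5. Ring order: the commercial cyclohexenedione ring is used as such; the only ring event is cyclopentane → cyclohexene of the acetylenic end in step 5.

Key step: step 5

Remark on numbering: carotenoid numbering is used, with the hydroxy‑ene ring C1–C6, the chain C7–C15 and C15'–C7', and the acetylenic ring C1'–C6'. The target is (3S,6R,3'R), all‑E, with the 3‑ and 6‑hydroxyls cis.

Assumption: the catalyst antipodes named in steps 2 and 12 are those expected from the usual sense of induction of these catalyst families; if a test reaction shows the opposite sense, the mirror‑image ligand is used.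

**Step 1**
Reactants: 1 2,2-dimethylcyclopentan-1-one
Product: 2 5,5-dimethylcyclopent-2-en-1-one
Conditions: IBX, DMSO/toluene, 70 °C
Reagents that add atoms: none
Why: IBX‑mediated alpha,beta‑dehydrogenation of a ketone; only one alpha carbon carries hydrogens, so a single enone should form.

**Step 2**
Reactants: 2 5,5-dimethylcyclopent-2-en-1-one
Product: 4 (4S)-4-hydroxy-2,2-dimethylcyclopentan-1-one, via boryl ketone 3 (not isolated)
Conditions: B2pin2, CuCl (cat.), NaOt-Bu (cat.), (R)-1-[(S)-2-(diphenylphosphino)ferrocenyl]ethyldicyclohexylphosphine (cat.), MeOH (2 equiv), THF, rt; then NaBO3·4H2O, THF/H2O, rt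
Reagents that add atoms: bis(pinacolato)diboron CC1(C)OB(OC1(C)C)B1OC(C)(C)C(C)(C)O1 (boron of 3); sodium perborate [Na+].[O-]OB=O (oxygen of 4)
Why: Copper‑catalysed enantioselective conjugate borylation of a cyclic enone followed by stereoretentive C–B oxidation; the chiral bisphosphine–copper boryl complex selects the enone face and sets the carbinol carbon (future C3').

**Step 3**
Reactants: 4 (4S)-4-hydroxy-2,2-dimethylcyclopentan-1-one
Product: 5 (4S)-4-[(tert-butyldimethylsilyl)oxy]-2,2-dimethylcyclopentan-1-one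
Conditions: TBSCl, imidazole, DMF, 0 °C → rt
Reagents that add atoms: tert-butyldimethylsilyl chloride CC(C)(C)[Si](C)(C)Cl
Why: Standard silylation of a secondary alcohol, which also removes the risk of dehydration of the beta‑hydroxy ketone in the following basic steps.

**Step 4**
Reactants: 5 (4S)-4-[(tert-butyldimethylsilyl)oxy]-2,2-dimethylcyclopentan-1-one
Product: 6 tert-butyl{[(1S)-3-(chloromethylidene)-4,4-dimethylcyclopentyl]oxy}dimethylsilane (E/Z mixture)
Conditions: Ph3PCH2Cl+ Cl−, NaN(SiMe3)2, THF, −78 °C → rt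
Reagents that add atoms: (chloromethyl)triphenylphosphonium chloride ClC[P+](c1ccccc1)(c1ccccc1)c1ccccc1.[Cl-]
Why: Wittig chloromethylenation of a cyclopentanone; the alkene geometry is irrelevant because both isomers lead to the same cyclohexyne in step 5.

**Step 5**
Reactants: 6 tert-butyl{[(1S)-3-(chloromethylidene)-4,4-dimethylcyclopentyl]oxy}dimethylsilane
Product: 10 tert-butyl{[(1R)-4-iodo-3,5,5-trimethylcyclohex-3-en-1-yl]oxy}dimethylsilane, via lithium carbenoid 7 (not isolated), via cyclohexyne 8 (not isolated), via vinyllithium 9 (not isolated)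
Conditions: s-BuLi (1.0 equiv), THF/Et2O, −105 °C; then MeLi (4 equiv, Et2O), −105 → −20 °C; then I2, −78 °C → rt
Reagents that add atoms: methyllithium [Li]C; iodine II
Why: Proposed new method: alpha‑lithiation of the vinyl chloride gives carbenoid 7, whose Fritsch–Buttenberg–Wiechell 1,2‑shift of a ring C–C bond onto the exocyclic carbon (loss of LiCl) enlarges the cyclopentane to the strained cyclohexyne 8; MeLi then adds across the alkyne and iodine traps vinyllithium 9. The closest known reaction types are the base‑induced ring enlargement of (halomethylidene)cycloalkanes to cycloalkynes with capture by a nucleophile, and the addition of organolithiums to cyclohexyne generated from 1‑halocyclohexenes. The six‑membered ring is closed by ring expansion (1,2‑alkyl migration from a five‑membered ring), not by a cyclisation mode, and either alpha carbon (CMe2 or CH2) gives the same alkyne. No new stereocentre is formed, and the silyloxy‑bearing carbon is beta to the carbenoid, so its configuration is carried through unchanged. The selectivity needed is regiochemical: MeLi must add to the sp carbon next to the CH2 (future C5') so that the carbanion and then iodine sit next to the gem‑dimethyl carbon (future C6'), which the neopentyl shielding of that carbon should secure. The operation builds the ring, the C5' methyl, the tetrasubstituted alkene and the coupling handle together.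

**Step 6**
Reactants: 10 tert-butyl{[(1R)-4-iodo-3,5,5-trimethylcyclohex-3-en-1-yl]oxy}dimethylsilane; 11 (2E)-3-methylpent-2-en-4-yn-1-ol
Product: 12 (2E)-5-{(4R)-4-[(tert-butyldimethylsilyl)oxy]-2,6,6-trimethylcyclohex-1-en-1-yl}-3-methylpent-2-en-4-yn-1-ol
Conditions: Pd(PPh3)4 (cat.), CuI (cat.), i-Pr2NH, THF, rt → 45 °C, degassed
Reagents that add atoms: none
Why: Sonogashira coupling (zerovalent palladium with a copper acetylide) of a hindered cyclohexenyl iodide with a terminal enyne; the E geometry of 11 is not touched.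

**Step 7**
Reactants: 12 (2E)-5-{(4R)-4-[(tert-butyldimethylsilyl)oxy]-2,6,6-trimethylcyclohex-1-en-1-yl}-3-methylpent-2-en-4-yn-1-ol
Product: 13 (1R)-4-[(3E)-5-hydroxy-3-methylpent-3-en-1-yn-1-yl]-3,5,5-trimethylcyclohex-3-en-1-ol
Conditions: Bu4NF, THF, 0 °C → rt
Reagents that add atoms: none
Why: Fluoride desilylation; the silyl group is removed here so that the acidic step 8 meets only the robust free homoallylic alcohol.

**Step 8**
Reactants: 13 (1R)-4-[(3E)-5-hydroxy-3-methylpent-3-en-1-yn-1-yl]-3,5,5-trimethylcyclohex-3-en-1-ol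
Product: 14 {(2E)-5-[(4R)-4-hydroxy-2,6,6-trimethylcyclohex-1-en-1-yl]-3-methylpent-2-en-4-yn-1-yl}triphenylphosphonium bromide
Conditions: PPh3·HBr, MeOH/CH2Cl2, rt
Reagents that add atoms: triphenylphosphine hydrobromide [Br-].[PH+](c1ccccc1)(c1ccccc1)c1ccccc1
Why: Phosphonium salt formation from an allylic alcohol via the delocalised allyl cation, as in the classical carotenoid C15 Wittig salts; only the primary allylic hydroxyl ionises, the ring homoallylic alcohol does not.

**Step 9**
Reactants: 14 {(2E)-5-[(4R)-4-hydroxy-2,6,6-trimethylcyclohex-1-en-1-yl]-3-methylpent-2-en-4-yn-1-yl}triphenylphosphonium bromide; 15 (2E,4E,6E)-2,7-dimethylocta-2,4,6-trienedial (3 equiv)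
Product: 17 (2E,4E,6E,8E,10E)-13-[(4R)-4-hydroxy-2,6,6-trimethylcyclohex-1-en-1-yl]-2,7,11-trimethyltrideca-2,4,6,8,10-pentaen-12-ynal, via phosphorus ylide 16 (not isolated)
Conditions: NaOMe, MeOH/CH2Cl2, 0 °C → rt; then heptane, 80 °C, short (Z → E at the new bond); crystallisation
Reagents that add atoms: none
Why: Wittig olefination with the dialdehyde in excess to favour mono‑olefination; the semi‑stabilised ylide should give an E/Z mixture at C11'=C12' that is equilibrated to E by brief warming.

**Step 10**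
Reactants: 17 (2E,4E,6E,8E,10E)-13-[(4R)-4-hydroxy-2,6,6-trimethylcyclohex-1-en-1-yl]-2,7,11-trimethyltrideca-2,4,6,8,10-pentaen-12-ynal
Product: 18 (2E,4E,6E,8E,10E)-13-[(4R)-4-hydroxy-2,6,6-trimethylcyclohex-1-en-1-yl]-2,7,11-trimethyltrideca-2,4,6,8,10-pentaen-12-yn-1-ol
Conditions: NaBH4, MeOH/CH2Cl2, 0 °C
Reagents that add atoms: none
Why: 1,2‑Reduction of a conjugated polyenal by borohydride, which leaves the polyene and the alkyne untouched.

**Step 11**
Reactants: 18 (2E,4E,6E,8E,10E)-13-[(4R)-4-hydroxy-2,6,6-trimethylcyclohex-1-en-1-yl]-2,7,11-trimethyltrideca-2,4,6,8,10-pentaen-12-yn-1-ol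
Product: 19 {(2E,4E,6E,8E,10E)-13-[(4R)-4-hydroxy-2,6,6-trimethylcyclohex-1-en-1-yl]-2,7,11-trimethyltrideca-2,4,6,8,10-pentaen-12-yn-1-yl}triphenylphosphonium bromide
Conditions: PPh3·HBr, MeOH/CH2Cl2, 0 °C → rt, dark
Reagents that add atoms: triphenylphosphine hydrobromide [Br-].[PH+](c1ccccc1)(c1ccccc1)c1ccccc1
Why: Phosphonium salt formation from a polyenylic alcohol (retinyl‑type Wittig salt formation); phosphine capture at the primary terminus of the delocalised cation keeps the polyene conjugated.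

**Step 12**
Reactants: 20 2,6,6-trimethylcyclohex-2-ene-1,4-dione (ketoisophorone)
Product: 21 (4R)-4-hydroxy-2,6,6-trimethylcyclohex-2-en-1-one
Conditions: RuCl[(R,R)-TsDPEN](p-cymene) (cat.), i-PrOH, rt
Reagents that add atoms: none
Why: Noyori asymmetric transfer hydrogenation; only the unhindered C4 carbonyl is reduced, and the catalyst distinguishes its alkenyl flank from its CH2 flank to set the carbinol configuration.

**Step 13**
Reactants: 11 (2E)-3-methylpent-2-en-4-yn-1-ol
Product: 22 tert-butyl{[(2E)-3-methylpent-2-en-4-yn-1-yl]oxy}diphenylsilane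
Conditions: TBDPSCl, imidazole, CH2Cl2, 0 °C → rt
Reagents that add atoms: tert-butyldiphenylsilyl chloride CC(C)(C)[Si](Cl)(c1ccccc1)c1ccccc1
Why: Standard silylation; the primary hydroxyl must be masked so that the Mitsunobu step later acts only on the ring carbinol.

**Step 14**
Reactants: 21 (4R)-4-hydroxy-2,6,6-trimethylcyclohex-2-en-1-one; 22 tert-butyl{[(2E)-3-methylpent-2-en-4-yn-1-yl]oxy}diphenylsilane (2.2 equiv)
Product: 24 (1R,4R)-1-[(3E)-5-{[tert-butyl(diphenyl)silyl]oxy}-3-methylpent-3-en-1-yn-1-yl]-2,6,6-trimethylcyclohex-2-ene-1,4-diol, via lithium acetylide 23 (not isolated)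
Conditions: n-BuLi (2.1 equiv), THF, −78 °C; then 21, −78 → 0 °C; aq NH4Cl
Reagents that add atoms: none
Why: 1,2‑Addition of a lithium acetylide to the hindered, non‑enolisable ring ketone (the first equivalent deprotonates the hydroxyl); in the enone half‑chair the axial methyl of the gem‑dimethyl group blocks one face, so the nucleophile should enter anti to it, which is the face syn to the pseudo‑equatorial C4 oxygen, and this sets the tertiary carbinol carbon (future C6) in the target configuration.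

**Step 15**
Reactants: 24 (1R,4R)-1-[(3E)-5-{[tert-butyl(diphenyl)silyl]oxy}-3-methylpent-3-en-1-yn-1-yl]-2,6,6-trimethylcyclohex-2-ene-1,4-diol
Product: 25 (1S,4R)-4-[(3E)-5-{[tert-butyl(diphenyl)silyl]oxy}-3-methylpent-3-en-1-yn-1-yl]-4-hydroxy-3,5,5-trimethylcyclohex-2-en-1-yl benzoate
Conditions: PPh3, DIAD, PhCO2H, toluene, −20 → 0 °C
Reagents that add atoms: benzoic acid OC(=O)c1ccccc1
Why: Mitsunobu inversion; benzoate displaces the oxyphosphonium group of the secondary allylic alcohol by SN2 (the tertiary alcohol does not react), which turns the 1,4‑trans diol into the 1,4‑cis relationship of the target (future C3 becomes S).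

**Step 16**
Reactants: 25 (1S,4R)-4-[(3E)-5-{[tert-butyl(diphenyl)silyl]oxy}-3-methylpent-3-en-1-yn-1-yl]-4-hydroxy-3,5,5-trimethylcyclohex-2-en-1-yl benzoate
Product: 26 (1S,4R)-4-hydroxy-4-[(3E)-5-hydroxy-3-methylpent-3-en-1-yn-1-yl]-3,5,5-trimethylcyclohex-2-en-1-yl benzoate
Conditions: Bu4NF, AcOH (buffer), THF, 0 °C
Reagents that add atoms: none
Why: Fluoride desilylation under buffered conditions that leave the benzoate in place; the free primary alkoxide is the form with precedent in the next reduction.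

**Step 17**
Reactants: 26 (1S,4R)-4-hydroxy-4-[(3E)-5-hydroxy-3-methylpent-3-en-1-yn-1-yl]-3,5,5-trimethylcyclohex-2-en-1-yl benzoate
Product: 27 (1R,4S)-1-[(1E,3E)-5-hydroxy-3-methylpenta-1,3-dien-1-yl]-2,6,6-trimethylcyclohex-2-ene-1,4-diol
Conditions: NaAlH2(OCH2CH2OMe)2 (Red-Al, excess), THF, 0 °C → rt; Rochelle salt work-up
Reagents that add atoms: none
Why: Hydroxyl‑directed trans‑hydroalumination of a propargylic alcohol gives the E alkene (C7=C8) after protonation, as in abscisic acid‑type enyne diol reductions; the same hydride cleaves the benzoate.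

**Step 18**
Reactants: 27 (1R,4S)-1-[(1E,3E)-5-hydroxy-3-methylpenta-1,3-dien-1-yl]-2,6,6-trimethylcyclohex-2-ene-1,4-diol
Product: 28 (2E,4E)-5-[(1R,4S)-1,4-dihydroxy-2,6,6-trimethylcyclohex-2-en-1-yl]-3-methylpenta-2,4-dienal
Conditions: TEMPO (cat.), PhI(OAc)2, NaHCO3, CH2Cl2, 0 °C
Reagents that add atoms: none
Why: Oxoammonium (TEMPO) oxidation, which is selective for the primary allylic alcohol over the secondary ring carbinol and the tertiary alcohol; the bicarbonate buffer protects the acid‑sensitive tertiary bis‑allylic alcohol.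

**Step 19**
Reactants: 19 {(2E,4E,6E,8E,10E)-13-[(4R)-4-hydroxy-2,6,6-trimethylcyclohex-1-en-1-yl]-2,7,11-trimethyltrideca-2,4,6,8,10-pentaen-12-yn-1-yl}triphenylphosphonium bromide; 28 (2E,4E)-5-[(1R,4S)-1,4-dihydroxy-2,6,6-trimethylcyclohex-2-en-1-yl]-3-methylpenta-2,4-dienal
Product: 30 all-E (3S,6R,3'R)-7',8'-didehydro-ε,β-carotene-3,6,3'-triol (CNP0113828.1), via phosphorus ylide 29 (not isolated)
Conditions: NaOMe (excess), MeOH/CH2Cl2, 0 °C → rt, dark, argon; then EtOAc, 60 °C, short (Z → E at C11=C12); crystallisation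
Reagents that add atoms: none
Why: Wittig olefination forming C11=C12 with all hydroxyls free, so no deprotection follows; the medium is basic to neutral throughout, which the tertiary bis‑allylic alcohol tolerates, and the Z isomer at the new bond should isomerise to all‑E on mild warming.

**Compound list**

1 | 2,2-dimethylcyclopentan-1-one | O=C1CCCC1(C)C | starting material
2 | 5,5-dimethylcyclopent-2-en-1-one | O=C1C=CCC1(C)C | intermediate
3 | (4S)-2,2-dimethyl-4-(4,4,5,5-tetramethyl-1,3,2-dioxaborolan-2-yl)cyclopentan-1-one (not isolated) | O=C1C[C@@H](B2OC(C)(C)C(C)(C)O2)CC1(C)C | intermediate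
4 | (4S)-4-hydroxy-2,2-dimethylcyclopentan-1-one | O=C1C[C@@H](O)CC1(C)C | intermediate
5 | (4S)-4-[(tert-butyldimethylsilyl)oxy]-2,2-dimethylcyclopentan-1-one | O=C1C[C@@H](O[Si](C)(C)C(C)(C)C)CC1(C)C | intermediate
6 | tert-butyl{[(1S)-3-(chloromethylidene)-4,4-dimethylcyclopentyl]oxy}dimethylsilane (E/Z mixture) | ClC=C1C[C@@H](O[Si](C)(C)C(C)(C)C)CC1(C)C | intermediate
7 | tert-butyl{[(1S)-3-[chloro(lithio)methylidene]-4,4-dimethylcyclopentyl]oxy}dimethylsilane (not isolated) | [Li]C(Cl)=C1C[C@@H](O[Si](C)(C)C(C)(C)C)CC1(C)C | intermediate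
8 | tert-butyl{[(1R)-5,5-dimethylcyclohex-3-yn-1-yl]oxy}dimethylsilane (not isolated) | C1#CC[C@@H](O[Si](C)(C)C(C)(C)C)CC1(C)C | intermediate
9 | {(4R)-4-[(tert-butyldimethylsilyl)oxy]-2,6,6-trimethylcyclohex-1-en-1-yl}lithium (not isolated) | [Li]C1=C(C)C[C@@H](O[Si](C)(C)C(C)(C)C)CC1(C)C | intermediate
10 | tert-butyl{[(1R)-4-iodo-3,5,5-trimethylcyclohex-3-en-1-yl]oxy}dimethylsilane | IC1=C(C)C[C@@H](O[Si](C)(C)C(C)(C)C)CC1(C)C | intermediate
11 | (2E)-3-methylpent-2-en-4-yn-1-ol | OC/C=C(\C)C#C | starting material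
12 | (2E)-5-{(4R)-4-[(tert-butyldimethylsilyl)oxy]-2,6,6-trimethylcyclohex-1-en-1-yl}-3-methylpent-2-en-4-yn-1-ol | OC/C=C(\C)C#CC1=C(C)C[C@@H](O[Si](C)(C)C(C)(C)C)CC1(C)C | intermediate
13 | (1R)-4-[(3E)-5-hydroxy-3-methylpent-3-en-1-yn-1-yl]-3,5,5-trimethylcyclohex-3-en-1-ol | OC/C=C(\C)C#CC1=C(C)C[C@@H](O)CC1(C)C | intermediate
14 | {(2E)-5-[(4R)-4-hydroxy-2,6,6-trimethylcyclohex-1-en-1-yl]-3-methylpent-2-en-4-yn-1-yl}triphenylphosphonium bromide | [Br-].C(/C=C(\C)C#CC1=C(C)C[C@@H](O)CC1(C)C)[P+](c2ccccc2)(c3ccccc3)c4ccccc4 | intermediate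
15 | (2E,4E,6E)-2,7-dimethylocta-2,4,6-trienedial | O=C/C(C)=C/C=C/C=C(C)/C=O | starting material
16 | ylide of 14 (not isolated) | [CH-](/C=C(\C)C#CC1=C(C)C[C@@H](O)CC1(C)C)[P+](c2ccccc2)(c3ccccc3)c4ccccc4 | intermediate
17 | (2E,4E,6E,8E,10E)-13-[(4R)-4-hydroxy-2,6,6-trimethylcyclohex-1-en-1-yl]-2,7,11-trimethyltrideca-2,4,6,8,10-pentaen-12-ynal | O=C/C(C)=C/C=C/C=C(C)/C=C/C=C(\C)C#CC1=C(C)C[C@@H](O)CC1(C)C | intermediate
18 | (2E,4E,6E,8E,10E)-13-[(4R)-4-hydroxy-2,6,6-trimethylcyclohex-1-en-1-yl]-2,7,11-trimethyltrideca-2,4,6,8,10-pentaen-12-yn-1-ol | OC/C(C)=C/C=C/C=C(C)/C=C/C=C(\C)C#CC1=C(C)C[C@@H](O)CC1(C)C | intermediate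
19 | {(2E,4E,6E,8E,10E)-13-[(4R)-4-hydroxy-2,6,6-trimethylcyclohex-1-en-1-yl]-2,7,11-trimethyltrideca-2,4,6,8,10-pentaen-12-yn-1-yl}triphenylphosphonium bromide | [Br-].C(/C(C)=C/C=C/C=C(C)/C=C/C=C(\C)C#CC1=C(C)C[C@@H](O)CC1(C)C)[P+](c2ccccc2)(c3ccccc3)c4ccccc4 | intermediate
20 | 2,6,6-trimethylcyclohex-2-ene-1,4-dione (ketoisophorone) | CC1=CC(=O)CC(C)(C)C1=O | starting material
21 | (4R)-4-hydroxy-2,6,6-trimethylcyclohex-2-en-1-one | CC1=C[C@H](O)CC(C)(C)C1=O | intermediate
22 | tert-butyl{[(2E)-3-methylpent-2-en-4-yn-1-yl]oxy}diphenylsilane | C#C/C(C)=C/CO[Si](c1ccccc1)(c1ccccc1)C(C)(C)C | intermediate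
23 | lithium acetylide of 22 (not isolated) | [Li]C#C/C(C)=C/CO[Si](c1ccccc1)(c1ccccc1)C(C)(C)C | intermediate
24 | (1R,4R)-1-[(3E)-5-{[tert-butyl(diphenyl)silyl]oxy}-3-methylpent-3-en-1-yn-1-yl]-2,6,6-trimethylcyclohex-2-ene-1,4-diol | CC1=C[C@H](O)CC(C)(C)[C@]1(O)C#C/C(C)=C/CO[Si](c2ccccc2)(c3ccccc3)C(C)(C)C | intermediate
25 | (1S,4R)-4-[(3E)-5-{[tert-butyl(diphenyl)silyl]oxy}-3-methylpent-3-en-1-yn-1-yl]-4-hydroxy-3,5,5-trimethylcyclohex-2-en-1-yl benzoate | CC1=C[C@@H](OC(=O)c2ccccc2)CC(C)(C)[C@]1(O)C#C/C(C)=C/CO[Si](c3ccccc3)(c4ccccc4)C(C)(C)C | intermediate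
26 | (1S,4R)-4-hydroxy-4-[(3E)-5-hydroxy-3-methylpent-3-en-1-yn-1-yl]-3,5,5-trimethylcyclohex-2-en-1-yl benzoate | CC1=C[C@@H](OC(=O)c2ccccc2)CC(C)(C)[C@]1(O)C#C/C(C)=C/CO | intermediate
27 | (1R,4S)-1-[(1E,3E)-5-hydroxy-3-methylpenta-1,3-dien-1-yl]-2,6,6-trimethylcyclohex-2-ene-1,4-diol | CC1=C[C@@H](O)CC(C)(C)[C@]1(O)/C=C/C(C)=C/CO | intermediate
28 | (2E,4E)-5-[(1R,4S)-1,4-dihydroxy-2,6,6-trimethylcyclohex-2-en-1-yl]-3-methylpenta-2,4-dienal | CC1=C[C@@H](O)CC(C)(C)[C@]1(O)/C=C/C(C)=C/C=O | intermediate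
29 | ylide of 19 (not isolated) | [CH-](/C(C)=C/C=C/C=C(C)/C=C/C=C(\C)C#CC1=C(C)C[C@@H](O)CC1(C)C)[P+](c2ccccc2)(c3ccccc3)c4ccccc4 | intermediate
30 | all-E (3S,6R,3'R)-7',8'-didehydro-ε,β-carotene-3,6,3'-triol (CNP0113828.1) | CC1=C[C@@H](O)CC(C)(C)[C@]1(O)/C=C/C(C)=C/C=C/C(C)=C/C=C/C=C(C)/C=C/C=C(\C)C#CC1=C(C)C[C@@H](O)CC1(C)C | target

**Step count and risks**

Total step count: 19. Longest linear sequence: 12 (steps 1–11, then step 19).

Steps most likely to fail:

Step 5 (Proposed new method). What may go wrong: methylation of carbenoid 7 at the carbenoid carbon by MeLi before the ring bond migrates, so that no ring enlargement occurs; or addition of MeLi to the hindered sp carbon of 8, which gives the regioisomeric iodide. The fallback uses known chemistry, keeps the five‑to‑six ring enlargement, and sets out from ketone 5. Lewis‑acid‑catalysed homologation of 5 with diazoethane (Sc(OTf)3 cat., toluene, −78 °C; Tiffeneau–Demjanov‑type insertion in which the less substituted CH2 migrates) should give (4R)-4-[(tert-butyldimethylsilyl)oxy]-2,2,6-trimethylcyclohexan-1-one F1 as a mixture of epimers at the methyl‑bearing carbon, both usable. Deprotonation at its only alpha C–H with KN(SiMe3)2 and trapping with PhNTf2 should give the tetrasubstituted enol triflate (4R)-4-[(tert-butyldimethylsilyl)oxy]-2,6,6-trimethylcyclohex-1-en-1-yl trifluoromethanesulfonate F2. Sonogashira coupling of F2 with 11 (Pd(PPh3)4, CuI, i-Pr2NH) comes back to the route at compound 12.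

Step 14. What may go wrong: the acetylide entering on the face anti to the C4 oxygen, that is, a facial selectivity opposite to the torsional model, which would set the tertiary carbinol carbon in the wrong configuration. The fallback changes the stereochemical plan from addition‑then‑inversion to direct cis addition and sets out from 20. Transfer hydrogenation with the antipodal catalyst RuCl[(S,S)-TsDPEN](p-cymene) gives (4S)-4-hydroxy-2,6,6-trimethylcyclohex-2-en-1-one F3. Addition of 23 then places the alkynyl group anti to the oxygen and gives directly the 1,4‑cis diol (1R,4S)-1-[(3E)-5-{[tert-butyl(diphenyl)silyl]oxy}-3-methylpent-3-en-1-yn-1-yl]-2,6,6-trimethylcyclohex-2-ene-1,4-diol F4, so no inversion is needed. Bu4NF gives (1R,4S)-1-[(3E)-5-hydroxy-3-methylpent-3-en-1-yn-1-yl]-2,6,6-trimethylcyclohex-2-ene-1,4-diol F5, and Red‑Al reduction as in step 17 comes back to the route at compound 27.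

Step 15. What may go wrong: ionisation of the allylic oxyphosphonium intermediate, with loss of stereochemical integrity, allylic transposition or elimination to a diene, instead of clean SN2 displacement. The fallback replaces substitution by oxidation–reduction and sets out from 24. MnO2 (CH2Cl2, rt) oxidises the secondary allylic alcohol to (4R)-4-[(3E)-5-{[tert-butyl(diphenyl)silyl]oxy}-3-methylpent-3-en-1-yn-1-yl]-4-hydroxy-3,5,5-trimethylcyclohex-2-en-1-one F6. LiBH(s-Bu)3 (THF, −78 °C) should deliver hydride to this isophorone‑type carbonyl from the face anti to the axial methyl of the gem‑dimethyl group and give the 1,4‑cis diol, which is the compound F4 described above. From there the path via F5 comes back to the route at compound 27.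

**Further compounds**

F1 | step 5 | (4R)-4-[(tert-butyldimethylsilyl)oxy]-2,2,6-trimethylcyclohexan-1-one (epimers at C6) | O=C1C(C)C[C@@H](O[Si](C)(C)C(C)(C)C)CC1(C)C
F2 | step 5 | (4R)-4-[(tert-butyldimethylsilyl)oxy]-2,6,6-trimethylcyclohex-1-en-1-yl trifluoromethanesulfonate | FC(F)(F)S(=O)(=O)OC1=C(C)C[C@@H](O[Si](C)(C)C(C)(C)C)CC1(C)C
F3 | step 14 | (4S)-4-hydroxy-2,6,6-trimethylcyclohex-2-en-1-one | CC1=C[C@@H](O)CC(C)(C)C1=O
F4 | step 14 | (1R,4S)-1-[(3E)-5-{[tert-butyl(diphenyl)silyl]oxy}-3-methylpent-3-en-1-yn-1-yl]-2,6,6-trimethylcyclohex-2-ene-1,4-diol | CC1=C[C@@H](O)CC(C)(C)[C@]1(O)C#C/C(C)=C/CO[Si](c2ccccc2)(c3ccccc3)C(C)(C)C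
F5 | step 14 | (1R,4S)-1-[(3E)-5-hydroxy-3-methylpent-3-en-1-yn-1-yl]-2,6,6-trimethylcyclohex-2-ene-1,4-diol | CC1=C[C@@H](O)CC(C)(C)[C@]1(O)C#C/C(C)=C/CO
F6 | step 15 | (4R)-4-[(3E)-5-{[tert-butyl(diphenyl)silyl]oxy}-3-methylpent-3-en-1-yn-1-yl]-4-hydroxy-3,5,5-trimethylcyclohex-2-en-1-one | CC1=CC(=O)CC(C)(C)[C@]1(O)C#C/C(C)=C/CO[Si](c2ccccc2)(c3ccccc3)C(C)(C)C
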